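Count everything in percent of the starting complex charged, and count the incoming ligand against that same complex. What stands in each flask at the end of the time given is the question below.

| setting | elm | larch | spring | midnight | summer | winter | dusk |
|---|---|---|---|---|---|---|---|
| starting complex | 20 mM | 20 mM | 20 mM | 20 mM | 20 mM | 20 mM | 20 mM |
| incoming ligand | 1.6 mM | 97 mM | 2.00 mM | 6.00 mM | 20.0 mM | 60.0 mM | 150 mM |
| remark | run made earlier | run made earlier |  |  |  |  |  |
| time |  |  | 50 min | 50 min | 50 min | 50 min | 50 min |

- elm (time / min: complex with two exchanged / %, starting complex / %): 4.00: 1.5, 96.0; 10.0: 0, 96.8; 20.0: 0.5, 92.7; 50.0: 0, 92.6
- larch (time / min: complex with two exchanged / %, starting complex / %): 6.00: 53.8, 6.6; 20.0: 81.0, 0; 30.0: 75.3, 0.1; 50.0: 72.2, 0.7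

(each reading ± 1 percentage point)

* amount of complex with two exchanged at the end, in percent of the starting complex charged for spring, midnight, summer, winter, dusk, in this order
* how the row runs (rises all the way / rises, then falls / hardly changes / falls all the way / falls, then rises)

- the earlier runs were read with a standard deviation of 1 percentage point
- "hardly changes" means that all values lie within two and a half points (for a concentration: within two and a half percent of the largest)

Two people dispute the row. Take spring, with h = 0.0500: h is the fill, the incoming ligand charged per starting complex charged, divided by 2. Midnight has h = 0.150 and summer h = 0.500.

The product is the complex with two exchanged. The counter says the product share is h itself, because each complex that reacts takes both ligands. That gives 5.00% for spring and 50.0% for summer. The counter points to larch, with 81.0% of product at 20.0 min. But the same view expects 4.00% in elm, and no elm reading of the product lies above 1.5%.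

The stepper says ligands arrive singly, and the second exchange runs at 0.5 of the speed of the first. Then the square root of the starting complex share and the square root of the product share add up to one. Larch at 6.00 min reads 0.990, with the scatter of its readings. Counting the ligand spent then gives a product share of h times h, while h is below one.

My own reckoning follows the stepper: 0.250% for spring, 2.25% for midnight, 25.0% for summer. Above a fill of one this rule stops, and I have no value of my own for winter or dusk. Larch falls from 81.0% to 72.2% between 20.0 min and 50.0 min, so something takes product away.

The forecast is the stepper's: 0.3%, 2%, 23%, 82%, 58%, so the row rises, then falls. Its ground is that “the singly exchanged complex forms first, one ligand each”. Its summer value of 23% lies below my 25.0%.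

The flask gives 0.234%, 2.11%, 22.7%, 83.7%, 54.6%, and the row rises, then falls.

    starting complex + incoming ligand → leaving ligand + complex with one exchanged (k = 6.40 M⁻¹ min⁻¹)
    complex with one exchanged + incoming ligand → leaving ligand + complex with two exchanged (k = 3.00 M⁻¹ min⁻¹)
    complex with two exchanged + incoming ligand ⇌ leaving ligand + complex with three exchanged (K = 0.440, k = 0.290 M⁻¹ min⁻¹)

The counter's region is the top of the row: near the turn at 59 mM, winter comes within 16 percentage points of full. Lower down, h times h comes close, with 0.250% against 0.234% in spring and 2.25% against 2.11% in midnight. In spring at 5.39 min, the first exchange uses incoming ligand 42 times as fast as the second. In midnight the incoming ligand, the limiting reagent, is down to 0.38% of its charge at the end, with 25.6% as complex with one exchanged and 2.11% as complex with two exchanged.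

The data are simulated for substances that don't exist; scatter was added.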